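**Plan**
1. Chain carbons are called C1' (benzylic CH2) to C16' (CH2OH). Retrosynthesis: first the two aryl O–CH3 bonds (hydroquinone masked as its dimethyl ether), then C4'–C5', then the ether C–O bond to farnesyl C1, then the C16'–O bond.
2. Enabling feature: the acyclic hexa-1,5-dien-3-ol unit C2'=C3'(CH3)–C4'H2–C5'H(OH)–C6'=C7' is the retron of a [2,3]-Wittig shift of a bis-allylic ether. The ether oxygen is the tether and ends as the C5' hydroxyl, so no helper has to be removed; the benzene ring only carries the masked hydroquinone.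
3. Forward: 2-allyl-6-methylphenol is taken to (R)-1-aryl-3-methylbut-3-en-2-ol, O-alkylated with (2E,6E)-farnesyl bromide, hydroxylated at the terminal E-methyl with SeO2, rearranged (C4'–C5' formed, chain complete), then demethylated oxidatively and reduced.
4. Stereochemistry: the C6' and C10' E-olefins are bought, the C14' E-olefin follows from the SeO2 mechanism, and C2'=C3' (E) and C5' (S) both arise in the Wittig step, C5' by transfer from the (R) carbinol set by CBS reduction.

Key step: step 9

Remark: commercial (2E,6E)-farnesyl bromide is assumed to be used as the single geometric isomer.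

**Step 1**
Reactants: 1 2-allyl-6-methylphenol
Product: 2 2-allyl-6-methyl-1,4-benzoquinone
Conditions: O2 (1 atm), Co(salen) (10 mol%), DMF, rt
Reagents that add atoms: dioxygen, O=O
Why: Cobalt–salen-catalysed aerobic oxidation of a 2,6-disubstituted phenol to the para-quinone, with both ortho positions blocked so that only the free para position is oxidised.

**Step 2**
Reactants: 2 2-allyl-6-methyl-1,4-benzoquinone
Product: 4 1-allyl-2,5-dimethoxy-3-methylbenzene, via 2-allyl-6-methylbenzene-1,4-diol 3 (not isolated)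
Conditions: Na2S2O4, Bu4NBr (cat.), THF/H2O, rt; then aq. NaOH, Me2SO4, rt, under N2
Reagents that add atoms: dimethyl sulfate, COS(=O)(=O)OC
Why: One-pot reductive methylation of a quinone (dithionite reduction, then phase-transfer Williamson O-methylation of both phenoxides), which avoids handling the air-sensitive hydroquinone.

**Step 3**
Reactants: 4 1-allyl-2,5-dimethoxy-3-methylbenzene
Product: 5 (2,5-dimethoxy-3-methylphenyl)acetaldehyde
Conditions: OsO4 (2 mol%), NaIO4, 2,6-lutidine, dioxane/H2O, rt
Reagents that add atoms: osmium tetroxide, O=[Os](=O)(=O)=O (catalytic oxygen carrier); sodium periodate, [Na+].[O-]I(=O)(=O)=O (terminal oxidant)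
Why: Lemieux–Johnson oxidation (dihydroxylation of the terminal olefin and periodate cleavage in situ) shortens the allyl group to the arylacetaldehyde, and the electron-rich ring is inert to these conditions.

**Step 4**
Reactants: 5 (2,5-dimethoxy-3-methylphenyl)acetaldehyde
Product: 6 rac-1-(2,5-dimethoxy-3-methylphenyl)-3-methylbut-3-en-2-ol
Conditions: isopropenylmagnesium bromide, CeCl3, THF, −78 °C; aq. NH4Cl
Reagents that add atoms: isopropenylmagnesium bromide, C=C(C)[Mg]Br
Why: Grignard addition run as the organocerium reagent to suppress enolisation of the arylacetaldehyde; the carbinol centre forms racemic and is erased in step 5.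

**Step 5**
Reactants: 6 rac-1-(2,5-dimethoxy-3-methylphenyl)-3-methylbut-3-en-2-ol
Product: 7 1-(2,5-dimethoxy-3-methylphenyl)-3-methylbut-3-en-2-one
Conditions: Dess–Martin periodinane, NaHCO3, CH2Cl2, 0 °C to rt
Reagents that add atoms: none
Why: Dess–Martin oxidation of a secondary allylic alcohol under buffered, non-basic conditions should give the α-methylene ketone without moving the double bond; 7 is used at once because it is a reactive Michael acceptor.

**Step 6**
Reactants: 7 1-(2,5-dimethoxy-3-methylphenyl)-3-methylbut-3-en-2-one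
Product: 8 (2R)-1-(2,5-dimethoxy-3-methylphenyl)-3-methylbut-3-en-2-ol
Conditions: (S)-2-methyl-CBS-oxazaborolidine (0.2 equiv), catecholborane, toluene, −78 °C; MeOH, aq. NaOH
Reagents that add atoms: none
Why: Corey–Bakshi–Shibata reduction, in which the ketone binds boron anti to its larger α-branched alkenyl group and takes hydride intramolecularly, so that the (S)-catalyst should give the (R)-carbinol (same sense as acetophenone to (R)-1-phenylethanol); catecholborane at −78 °C avoids hydroboration of the 1,1-disubstituted alkene.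

**Step 7**
Reactants: 8 (2R)-1-(2,5-dimethoxy-3-methylphenyl)-3-methylbut-3-en-2-ol; 9 (2E,6E)-farnesyl bromide
Product: 10 1-[(2R)-3-methyl-2-{[(2E,6E)-3,7,11-trimethyldodeca-2,6,10-trien-1-yl]oxy}but-3-en-1-yl]-2,5-dimethoxy-3-methylbenzene
Conditions: NaH, THF/DMF, 0 °C; then 9, Bu4NI (cat.), 0 °C to rt
Reagents that add atoms: none
Why: Williamson ether synthesis by SN2 displacement at the primary allylic bromide; the C–O bond of the stereocentre is not broken, so the (R) configuration and the olefin geometries are kept.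

**Step 8**
Reactants: 10 the farnesyl ether from step 7
Product: 11 (2E,6E,10E)-12-{[(2R)-1-(2,5-dimethoxy-3-methylphenyl)-3-methylbut-3-en-2-yl]oxy}-2,6,10-trimethyldodeca-2,6,10-trien-1-ol
Conditions: SeO2 (0.3 equiv), t-BuOOH, salicylic acid (cat.), CH2Cl2, 0 °C to rt, stopped at partial conversion
Reagents that add atoms: selenium dioxide, O=[Se]=O (catalytic oxygen carrier); tert-butyl hydroperoxide, CC(C)(C)OO (terminal oxidant)
Why: Catalytic Riley oxidation (ene reaction, then [2,3]-shift of the allylseleninic acid) should hydroxylate the E-methyl group of the terminal trisubstituted olefin, the most electron-rich and least hindered one since the two olefins flanking the ether oxygen are deactivated inductively, and the mechanism delivers the E-allylic alcohol.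

**Step 9**
Reactants: 11 the hydroxy bis-allylic ether from step 8
Product: 13 (2E,6E,10E,12S,14E)-16-(2,5-dimethoxy-3-methylphenyl)-2,6,10,14-tetramethylhexadeca-2,6,10,14-tetraene-1,12-diol, via dilithio alkoxide carbanion 12 (not isolated)
Conditions: n-BuLi (3 equiv), THF, −78 to −25 °C; aq. NH4Cl
Reagents that add atoms: none
Why: [2,3]-Wittig rearrangement of a bis-allylic ether: the first equivalent of n-BuLi makes the C16' lithium alkoxide (which shuts off deprotonation next to that oxygen), the second removes a proton from the farnesyl O–CH2 (C5'), the only primary α-oxy allylic position (the other α-carbon is a substituted methine and should be lithiated far more slowly), and the α-oxy allyllithium 12 rearranges suprafacially through a five-membered envelope transition state in which the C2'–O bond breaks, the C4'–C5' bond forms and the isopropenyl double bond moves to C2'=C3'. The closest known reaction type is the [2,3]-Wittig rearrangement of unsymmetrical bis-allylic ethers of secondary allylic alcohols to 1,5-dien-3-ols; no ring is closed. The new stereocentre C5' is controlled by the (R) ether carbon, which is destroyed in the same event: with the arylmethyl group pseudo-equatorial (which also gives the E C2'=C3' bond) and the trisubstituted alkenyl group on the carbanion exo, turned away from the 3'-methyl group, the carbanion adds to the face of C4' that gives (S). The step needs [2,3]- over [1,2]-shift (low temperature, allyl migrating group), E over Z at the new trisubstituted olefin (the alkenyl group on the stabilised carbanion lies on the side of the pseudo-axial position and should push the arylmethyl group equatorial, unlike in the unstabilised stannylmethyl variant), and lithiation at C5' rather than ortho or benzylic metalation of the dimethoxyarene (slow with n-BuLi in THF without TMEDA at these temperatures).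

**Step 10**
Reactants: 13 the dimethoxyarene diol from step 9
Product: 15 2-[(2E,5S,6E,10E,14E)-5,16-dihydroxy-3,7,11,15-tetramethylhexadeca-2,6,10,14-tetraen-1-yl]-6-methylbenzene-1,4-diol, via quinone 14 (not isolated)
Conditions: (NH4)2Ce(NO3)6, MeCN/H2O, 0 °C; extract into Et2O, then shake with aq. Na2S2O4 under Ar
Reagents that add atoms: water, O
Why: Ceric ammonium nitrate oxidative demethylation of a 1,4-dimethoxyarene (two one-electron oxidations, water adds at the ipso carbons and methanol leaves) should give quinone 14 without touching the isolated olefins or the alcohols, and dithionite reduces 14 to the hydroquinone; the stereocentre and the olefins are not involved.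

**Compound list**
1 | 2-allyl-6-methylphenol | C=CCc1cccc(C)c1O | starting material
2 | 2-allyl-6-methyl-1,4-benzoquinone | C=CCC1=CC(=O)C=C(C)C1=O | intermediate
3 | 2-allyl-6-methylbenzene-1,4-diol (not isolated) | C=CCc1cc(O)cc(C)c1O | intermediate
4 | 1-allyl-2,5-dimethoxy-3-methylbenzene | C=CCc1cc(OC)cc(C)c1OC | intermediate
5 | (2,5-dimethoxy-3-methylphenyl)acetaldehyde | O=CCc1cc(OC)cc(C)c1OC | intermediate
6 | rac-1-(2,5-dimethoxy-3-methylphenyl)-3-methylbut-3-en-2-ol | C=C(C)C(O)Cc1cc(OC)cc(C)c1OC | intermediate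
7 | 1-(2,5-dimethoxy-3-methylphenyl)-3-methylbut-3-en-2-one | C=C(C)C(=O)Cc1cc(OC)cc(C)c1OC | intermediate
8 | (2R)-1-(2,5-dimethoxy-3-methylphenyl)-3-methylbut-3-en-2-ol | C=C(C)[C@H](O)Cc1cc(OC)cc(C)c1OC | intermediate
9 | (2E,6E)-farnesyl bromide, (2E,6E)-1-bromo-3,7,11-trimethyldodeca-2,6,10-triene | CC(C)=CCC/C(C)=C/CC/C(C)=C/CBr | starting material
10 | 1-[(2R)-3-methyl-2-{[(2E,6E)-3,7,11-trimethyldodeca-2,6,10-trien-1-yl]oxy}but-3-en-1-yl]-2,5-dimethoxy-3-methylbenzene | C=C(C)[C@H](OC/C=C(\C)CC/C=C(\C)CCC=C(C)C)Cc1cc(OC)cc(C)c1OC | intermediate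
11 | (2E,6E,10E)-12-{[(2R)-1-(2,5-dimethoxy-3-methylphenyl)-3-methylbut-3-en-2-yl]oxy}-2,6,10-trimethyldodeca-2,6,10-trien-1-ol | C=C(C)[C@H](OC/C=C(\C)CC/C=C(\C)CC/C=C(\C)CO)Cc1cc(OC)cc(C)c1OC | intermediate
12 | dilithium salt of 11, deprotonated at the hydroxyl group and at the farnesyl O–CH2 carbon (not isolated) | C=C(C)[C@H](O[CH-]/C=C(\C)CC/C=C(\C)CC/C=C(\C)C[O-])Cc1cc(OC)cc(C)c1OC.[Li+].[Li+] | intermediate
13 | (2E,6E,10E,12S,14E)-16-(2,5-dimethoxy-3-methylphenyl)-2,6,10,14-tetramethylhexadeca-2,6,10,14-tetraene-1,12-diol | C/C(=C\CC/C(C)=C/CC/C(C)=C/[C@@H](O)C/C(C)=C/Cc1cc(OC)cc(C)c1OC)CO | intermediate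
14 | 2-[(2E,5S,6E,10E,14E)-5,16-dihydroxy-3,7,11,15-tetramethylhexadeca-2,6,10,14-tetraen-1-yl]-6-methyl-1,4-benzoquinone (not isolated) | C/C(=C\CC/C(C)=C/CC/C(C)=C/[C@@H](O)C/C(C)=C/CC1=CC(=O)C=C(C)C1=O)CO | intermediate
15 | 2-[(2E,5S,6E,10E,14E)-5,16-dihydroxy-3,7,11,15-tetramethylhexadeca-2,6,10,14-tetraen-1-yl]-6-methylbenzene-1,4-diol | C/C(=C\CC/C(C)=C/CC/C(C)=C/[C@@H](O)C/C(C)=C/Cc1cc(O)cc(C)c1O)CO | target

**Count**
Total steps: 10. Longest linear sequence: 10 steps (1 to 15); 9 is bought.

**Steps most likely to fail**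

Step 9. The shift may pass to a notable extent through the transition state with the arylmethyl group pseudo-axial, because the 3'-methyl group lowers the usual equatorial preference. That would give E/Z mixtures at C2'=C3' and, coupled to it, loss of enantiomeric purity at C5'. A [1,2]-shift or base-induced elimination across C1'–C2' may also compete. The fallback sets out from 5 and comes back at 13; it fixes the olefin geometry before the C4'–C5' bond is made and sets C5' by reagent control.
- Aldehyde 5 is condensed with ethyl 2-(triphenylphosphoranylidene)propanoate (CH2Cl2, rt) to ethyl (2E)-4-(2,5-dimethoxy-3-methylphenyl)-2-methylbut-2-enoate F1.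
- DIBAL-H (CH2Cl2, −78 °C) reduces it to (2E)-4-(2,5-dimethoxy-3-methylphenyl)-2-methylbut-2-en-1-ol F2.
- MsCl, LiCl and s-collidine in DMF give 1-[(2E)-4-chloro-3-methylbut-2-en-1-yl]-2,5-dimethoxy-3-methylbenzene F3.
- In parallel, commercial (2E,6E)-farnesyl acetate F4 is hydroxylated (SeO2 cat., t-BuOOH) to (2E,6E,10E)-12-hydroxy-3,7,11-trimethyldodeca-2,6,10-trien-1-yl acetate F5.
- TBSCl and imidazole give (2E,6E,10E)-12-(tert-butyldimethylsilyloxy)-3,7,11-trimethyldodeca-2,6,10-trien-1-yl acetate F6.
- K2CO3 in MeOH gives (2E,6E,10E)-12-(tert-butyldimethylsilyloxy)-3,7,11-trimethyldodeca-2,6,10-trien-1-ol F7, and MnO2 gives (2E,6E,10E)-12-(tert-butyldimethylsilyloxy)-3,7,11-trimethyldodeca-2,6,10-trienal F8.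
- The allylbarium reagent from F3 (activated barium from BaI2 and lithium biphenylide, THF, −78 °C) should add to F8 through its α-carbon with retention of the E geometry, giving rac-(2E,6E,10E,14E)-1-(tert-butyldimethylsilyloxy)-16-(2,5-dimethoxy-3-methylphenyl)-2,6,10,14-tetramethylhexadeca-2,6,10,14-tetraen-12-ol F9.
- Dess–Martin oxidation gives (2E,6E,10E,14E)-1-(tert-butyldimethylsilyloxy)-16-(2,5-dimethoxy-3-methylphenyl)-2,6,10,14-tetramethylhexadeca-2,6,10,14-tetraen-12-one F10.
- (R)-CBS catalyst with catecholborane should give (2E,6E,10E,12S,14E)-1-(tert-butyldimethylsilyloxy)-16-(2,5-dimethoxy-3-methylphenyl)-2,6,10,14-tetramethylhexadeca-2,6,10,14-tetraen-12-ol F11, and TBAF in THF then gives 13.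

Step 8. SeO2 may also attack the internal trisubstituted olefins or the isopropenyl methyl group, or over-oxidise the new alcohol to the enal, so that conversion of the valuable ether 10 into 11 stays low. The fallback sets out from 8 and comes back at 11; it brings the hydroxyl group in with the farnesyl unit.
- The silyl ether F7 (made from farnesyl acetate as described under step 9) is converted with CBr4 and PPh3 (CH2Cl2, 0 °C) into (2E,6E,10E)-1-bromo-12-(tert-butyldimethylsilyloxy)-3,7,11-trimethyldodeca-2,6,10-triene F12.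
- F12 alkylates the sodium alkoxide of 8 (NaH, THF/DMF) to give tert-butyl{[(2E,6E,10E)-12-{[(2R)-1-(2,5-dimethoxy-3-methylphenyl)-3-methylbut-3-en-2-yl]oxy}-2,6,10-trimethyldodeca-2,6,10-trien-1-yl]oxy}dimethylsilane F13.
- TBAF in THF releases 11.

Step 6. Facial selectivity may be poor, because the catalyst must tell an isopropenyl from an arylmethyl group, and the enone 7 may dimerise or polymerise before it is reduced. The fallback sets out from 4 and comes back at 8; it sets the stereocentre by epoxidation instead of ketone reduction and also bypasses the enolisable aldehyde 5.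
- Cross-metathesis of 4 with 2-methyl-2-butene (Grubbs second-generation catalyst, CH2Cl2, 40 °C) gives 2,5-dimethoxy-1-methyl-3-(3-methylbut-2-en-1-yl)benzene F14.
- Shi epoxidation with the D-fructose-derived ketone (Oxone, K2CO3, MeCN/dimethoxymethane/buffer, 0 °C) should give (3R)-3-[(2,5-dimethoxy-3-methylphenyl)methyl]-2,2-dimethyloxirane F15.
- Diethylaluminium 2,2,6,6-tetramethylpiperidide (toluene, 0 °C) removes a methyl proton and opens the tertiary C–O bond, which leaves the secondary C–O bond and its configuration intact and gives 8.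

**Further compounds**
F1 | step 9 | ethyl (2E)-4-(2,5-dimethoxy-3-methylphenyl)-2-methylbut-2-enoate | CCOC(=O)/C(C)=C/Cc1cc(OC)cc(C)c1OC
F2 | step 9 | (2E)-4-(2,5-dimethoxy-3-methylphenyl)-2-methylbut-2-en-1-ol | OC/C(C)=C/Cc1cc(OC)cc(C)c1OC
F3 | step 9 | 1-[(2E)-4-chloro-3-methylbut-2-en-1-yl]-2,5-dimethoxy-3-methylbenzene | ClC/C(C)=C/Cc1cc(OC)cc(C)c1OC
F4 | step 9 | (2E,6E)-farnesyl acetate | CC(C)=CCC/C(C)=C/CC/C(C)=C/COC(C)=O
F5 | step 9 | (2E,6E,10E)-12-hydroxy-3,7,11-trimethyldodeca-2,6,10-trien-1-yl acetate | OC/C(C)=C/CC/C(C)=C/CC/C(C)=C/COC(C)=O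
F6 | step 9 | (2E,6E,10E)-12-(tert-butyldimethylsilyloxy)-3,7,11-trimethyldodeca-2,6,10-trien-1-yl acetate | CC(C)(C)[Si](C)(C)OC/C(C)=C/CC/C(C)=C/CC/C(C)=C/COC(C)=O
F7 | step 9 | (2E,6E,10E)-12-(tert-butyldimethylsilyloxy)-3,7,11-trimethyldodeca-2,6,10-trien-1-ol | CC(C)(C)[Si](C)(C)OC/C(C)=C/CC/C(C)=C/CC/C(C)=C/CO
F8 | step 9 | (2E,6E,10E)-12-(tert-butyldimethylsilyloxy)-3,7,11-trimethyldodeca-2,6,10-trienal | CC(C)(C)[Si](C)(C)OC/C(C)=C/CC/C(C)=C/CC/C(C)=C/C=O
F9 | step 9 | rac-(2E,6E,10E,14E)-1-(tert-butyldimethylsilyloxy)-16-(2,5-dimethoxy-3-methylphenyl)-2,6,10,14-tetramethylhexadeca-2,6,10,14-tetraen-12-ol | CC(C)(C)[Si](C)(C)OC/C(C)=C/CC/C(C)=C/CC/C(C)=C/C(O)C/C(C)=C/Cc1cc(OC)cc(C)c1OC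
F10 | step 9 | (2E,6E,10E,14E)-1-(tert-butyldimethylsilyloxy)-16-(2,5-dimethoxy-3-methylphenyl)-2,6,10,14-tetramethylhexadeca-2,6,10,14-tetraen-12-one | CC(C)(C)[Si](C)(C)OC/C(C)=C/CC/C(C)=C/CC/C(C)=C/C(=O)C/C(C)=C/Cc1cc(OC)cc(C)c1OC
F11 | step 9 | (2E,6E,10E,12S,14E)-1-(tert-butyldimethylsilyloxy)-16-(2,5-dimethoxy-3-methylphenyl)-2,6,10,14-tetramethylhexadeca-2,6,10,14-tetraen-12-ol | CC(C)(C)[Si](C)(C)OC/C(C)=C/CC/C(C)=C/CC/C(C)=C/[C@@H](O)C/C(C)=C/Cc1cc(OC)cc(C)c1OC
F12 | step 8 | (2E,6E,10E)-1-bromo-12-(tert-butyldimethylsilyloxy)-3,7,11-trimethyldodeca-2,6,10-triene | CC(C)(C)[Si](C)(C)OC/C(C)=C/CC/C(C)=C/CC/C(C)=C/CBr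
F13 | step 8 | tert-butyl{[(2E,6E,10E)-12-{[(2R)-1-(2,5-dimethoxy-3-methylphenyl)-3-methylbut-3-en-2-yl]oxy}-2,6,10-trimethyldodeca-2,6,10-trien-1-yl]oxy}dimethylsilane | C=C(C)[C@H](OC/C=C(\C)CC/C=C(\C)CC/C=C(\C)CO[Si](C)(C)C(C)(C)C)Cc1cc(OC)cc(C)c1OC
F14 | step 6 | 2,5-dimethoxy-1-methyl-3-(3-methylbut-2-en-1-yl)benzene | CC(C)=CCc1cc(OC)cc(C)c1OC
F15 | step 6 | (3R)-3-[(2,5-dimethoxy-3-methylphenyl)methyl]-2,2-dimethyloxirane | CC1(C)O[C@@H]1Cc1cc(OC)cc(C)c1OC
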